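**Retrosynthetic overview**
- The depside is cut at the aryl–O bond, not the acyl–O bond: the A-ring keto acid acts as an O-nucleophile toward a B-ring arylboronic acid (Cu-mediated Chan–Lam esterification). The carboxyl is never activated, so the free ketone cannot collapse to the isocoumarin, which is the sink of acyl-activation routes.
- The A-ring keto acid comes from saponification of a 3-heptylisocoumarin, made by carboxylate-directed Rh(III) C–H acylmethylation/annulation of 2-hydroxy-4-methoxybenzoic acid with an octanoyl-derived sulfoxonium ylide.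
- The B-ring boronic acid comes from benzyl orsellinate by selective 4-O-triflation and Pd borylation; the last step is hydrogenolysis of the benzyl ester.
- Rings: both benzene rings are bought intact; the only ring formed is the isocoumarin lactone (step 2), and it is opened again in step 3.

Assumption: the target SMILES has no stereocentre and no stereogenic double bond, so it is achiral and needs no stereocontrol; the four starting materials are taken as commercial.

**Route**

Step 1
Reactants: 1 trimethylsulfoxonium iodide; 2 octanoyl chloride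
Product: 4 1-[dimethyl(oxo)-λ6-sulfanylidene]nonan-2-one, via dimethylsulfoxonium methylide 3 (not isolated)
Conditions: 1 (3 equiv), KOt-Bu (3 equiv), THF, reflux, 2 h; then 2 (1 equiv), 0 °C to rt
Reagents that add atoms: none
Why: Acylation of the Corey–Chaykovsky ylide by the acid chloride, with a second equivalent of ylide deprotonating the acylsulfoxonium salt to the stabilised β-keto sulfoxonium ylide.

Step 2
Reactants: 4 1-[dimethyl(oxo)-λ6-sulfanylidene]nonan-2-one; 5 2-hydroxy-4-methoxybenzoic acid
Product: 7 3-heptyl-8-hydroxy-6-methoxy-1H-isochromen-1-one, via ring-open keto acid 6 (not isolated)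
Conditions: [Cp*RhCl2]2 (2.5 mol %), AgSbF6 (10 mol %), NaOAc (0.5 equiv), HFIP, 80 °C
Reagents that add atoms: none
Why: Carboxylate-directed Rh(III) C–H activation at C6 (the only free ortho C–H), carbene migratory insertion from the sulfoxonium ylide with loss of DMSO, protodemetalation to keto acid 6 and enol-lactonisation, a known Rh(III) C–H acylmethylation/annulation of benzoic acids that installs the whole 2-oxononyl chain in one step.

Step 3
Reactants: 7 3-heptyl-8-hydroxy-6-methoxy-1H-isochromen-1-one
Product: 6 2-hydroxy-4-methoxy-6-(2-oxononyl)benzoic acid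
Conditions: 2 M aq KOH, 1,4-dioxane, 60 °C; then 1 M HCl, 0 °C, to pH 3; extract, concentrate below 25 °C
Reagents that add atoms: potassium hydroxide, [K+].[OH-]
Why: Saponification of the enol lactone, in which hydroxide adds to C1, the ring opens to carboxylate plus enolate, the enolate ketonises and cannot re-close in base, and cold acidification frees the keto acid.

Step 4
Reactants: 8 2,4-dihydroxy-6-methylbenzoic acid (orsellinic acid)
Product: 9 benzyl 2,4-dihydroxy-6-methylbenzoate
Conditions: BnBr (1.05 equiv), KHCO3 (1.1 equiv), DMF, rt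
Reagents that add atoms: benzyl bromide, BrCc1ccccc1
Why: Chemoselective SN2 O-alkylation of the carboxylate, since bicarbonate does not ionise the phenols appreciably.

Step 5
Reactants: 9 benzyl 2,4-dihydroxy-6-methylbenzoate
Product: 10 benzyl 2-hydroxy-6-methyl-4-(trifluoromethylsulfonyloxy)benzoate
Conditions: PhNTf2 (1.05 equiv), Et3N (1.2 equiv), CH2Cl2, 0 °C to rt
Reagents that add atoms: N-phenyl-bis(trifluoromethanesulfonimide), FC(F)(F)S(=O)(=O)N(c1ccccc1)S(=O)(=O)C(F)(F)F
Why: Selective O-sulfonylation of the more acidic, non-chelated 4-OH, the 2-OH being locked in a hydrogen bond to the ester carbonyl.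

Step 6
Reactants: 10 benzyl 2-hydroxy-6-methyl-4-(trifluoromethylsulfonyloxy)benzoate
Product: 11 [4-(benzyloxycarbonyl)-3-hydroxy-5-methylphenyl]boronic acid
Conditions: B2(OH)4 (3 equiv), XPhos Pd G2 (2 mol %), XPhos (4 mol %), KOAc (3 equiv), EtOH, 80 °C
Reagents that add atoms: tetrahydroxydiboron, OB(O)B(O)O
Why: Miyaura-type Pd(0) borylation of the aryl triflate with bis-boronic acid, which gives the free arylboronic acid directly and leaves the phenol and benzyl ester alone.

Step 7
Reactants: 6 2-hydroxy-4-methoxy-6-(2-oxononyl)benzoic acid; 11 [4-(benzyloxycarbonyl)-3-hydroxy-5-methylphenyl]boronic acid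
Product: 12 benzyl 2-hydroxy-4-{[2-hydroxy-4-methoxy-6-(2-oxononyl)benzoyl]oxy}-6-methylbenzoate
Conditions: 11 (2 equiv), Cu(OTf)2 (0.4 equiv), urea (0.4 equiv), EtOAc, air, 60 °C
Reagents that add atoms: none
Why: Chan–Lam-type Cu(II)/O2 oxidative O-arylation of a carboxylic acid with an arylboronic acid (Cu carboxylate, B-to-Cu transmetalation, C–O reductive elimination from Cu(III)), so the carboxyl carbon is never electrophilic and the free ketone cannot lactonise to 7, while the hindered 2,6-disubstituted acid reacts as an unhindered O-nucleophile and the hydrogen-bonded phenols stay out without amine base.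

Step 8
Reactants: 12 benzyl 2-hydroxy-4-{[2-hydroxy-4-methoxy-6-(2-oxononyl)benzoyl]oxy}-6-methylbenzoate
Product: 13 2-hydroxy-4-{[2-hydroxy-4-methoxy-6-(2-oxononyl)benzoyl]oxy}-6-methylbenzoic acid (target)
Conditions: H2 (1 atm), 10 % Pd/C, EtOAc, rt
Reagents that add atoms: none
Why: Neutral hydrogenolysis of the benzyl ester, which leaves the depside ester, the dialkyl ketone and the aryl methyl ether untouched and supplies no acid or base to trigger lactonisation.

**Compound list**

1 | trimethylsulfoxonium iodide | C[S+](C)(C)=O.[I-] | starting material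
2 | octanoyl chloride | CCCCCCCC(=O)Cl | starting material
3 | dimethylsulfoxonium methylide | [CH2-][S+](C)(C)=O | intermediate
4 | 1-[dimethyl(oxo)-λ6-sulfanylidene]nonan-2-one | CCCCCCCC(=O)C=S(C)(C)=O | intermediate
5 | 2-hydroxy-4-methoxybenzoic acid | COc1ccc(C(=O)O)c(O)c1 | starting material
6 | 2-hydroxy-4-methoxy-6-(2-oxononyl)benzoic acid | CCCCCCCC(=O)Cc1cc(OC)cc(O)c1C(=O)O | intermediate
7 | 3-heptyl-8-hydroxy-6-methoxy-1H-isochromen-1-one | CCCCCCCc1cc2cc(OC)cc(O)c2c(=O)o1 | intermediate
8 | 2,4-dihydroxy-6-methylbenzoic acid (orsellinic acid) | Cc1cc(O)cc(O)c1C(=O)O | starting material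
9 | benzyl 2,4-dihydroxy-6-methylbenzoate | Cc1cc(O)cc(O)c1C(=O)OCc1ccccc1 | intermediate
10 | benzyl 2-hydroxy-6-methyl-4-(trifluoromethylsulfonyloxy)benzoate | Cc1cc(OS(=O)(=O)C(F)(F)F)cc(O)c1C(=O)OCc1ccccc1 | intermediate
11 | [4-(benzyloxycarbonyl)-3-hydroxy-5-methylphenyl]boronic acid | Cc1cc(B(O)O)cc(O)c1C(=O)OCc1ccccc1 | intermediate
12 | benzyl 2-hydroxy-4-{[2-hydroxy-4-methoxy-6-(2-oxononyl)benzoyl]oxy}-6-methylbenzoate | CCCCCCCC(=O)Cc1cc(OC)cc(O)c1C(=O)Oc1cc(C)c(C(=O)OCc2ccccc2)c(O)c1 | intermediate
13 | 2-hydroxy-4-{[2-hydroxy-4-methoxy-6-(2-oxononyl)benzoyl]oxy}-6-methylbenzoic acid | CCCCCCCC(=O)Cc1cc(OC)cc(O)c1C(=O)Oc1cc(C)c(C(=O)O)c(O)c1 | target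

**Step count**

Total steps: 8. Longest linear sequence: 5 steps (1, 2, 3, 7, 8; the B-ring branch 4, 5, 6, 7, 8 is equally long).

**Three steps most likely to fail**

Step 7 (Chan–Lam esterification). The salicylate unit of 6 may chelate copper, a phenol may be O-arylated instead, or the Lewis-acidic copper may close 6 back to 7. The fallback sets out from 11 and comes back at 12. Treat 11 with PhI(OAc)2 and BF3·OEt2 in CH2Cl2 at –78 °C to rt to obtain [4-(benzyloxycarbonyl)-3-hydroxy-5-methylphenyl](phenyl)iodonium tetrafluoroborate F1. Then deprotonate 6 with exactly 1 equiv KOt-Bu in toluene and warm it with F1 to 80 °C. Metal-free ligand coupling at iodine(III) transfers the more electron-poor, ester-bearing aryl group to the carboxylate oxygen, releases iodobenzene and gives 12.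

Step 2 (Rh(III) C–H annulation on a free salicylic acid). Chelation of rhodium by the salicylate, carbene O–H insertion into the phenol, or protodecarboxylation may win. The fallback sets out from 2 and comes back at 7. Convert 2 with N,O-dimethylhydroxylamine hydrochloride and Et3N into N-methoxy-N-methyloctanamide F2. Deprotonate commercial 2,4-dimethoxy-6-methylbenzoic acid F3 with LDA (2.2 equiv, THF, –78 to 0 °C) to the carboxylate/benzylic dianion and acylate it with F2 to give 2,4-dimethoxy-6-(2-oxononyl)benzoic acid F4. Close F4 in warm Ac2O to 3-heptyl-6,8-dimethoxy-1H-isochromen-1-one F5. BCl3 in CH2Cl2 (–78 to 0 °C) then removes only the peri 8-O-methyl group, by chelation to the lactone carbonyl, and gives 7.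

Step 3 (isolation of the free salicylic keto acid). On acidification or concentration 6 can re-lactonise to 7 or lose CO2, and its free ortho-hydroxyl also burdens step 7. The fallback sets out from 7 and comes back at 13. Benzylate 7 (BnBr, K2CO3, DMF, 60 °C) to 8-(benzyloxy)-3-heptyl-6-methoxy-1H-isochromen-1-one F6. Saponify it as in step 3 to 2-(benzyloxy)-4-methoxy-6-(2-oxononyl)benzoic acid F7, which has no free ortho-hydroxyl, is much less prone to decarboxylation and does not chelate copper. Couple F7 with 11 under the step 7 conditions to benzyl 4-{[2-(benzyloxy)-4-methoxy-6-(2-oxononyl)benzoyl]oxy}-2-hydroxy-6-methylbenzoate F8. Hydrogenolysis as in step 8 then removes both benzyl groups and gives 13.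

**Further compounds**

F1 | step 7 | [4-(benzyloxycarbonyl)-3-hydroxy-5-methylphenyl](phenyl)iodonium tetrafluoroborate | Cc1cc([I+]c2ccccc2)cc(O)c1C(=O)OCc1ccccc1.F[B-](F)(F)F
F2 | step 2 | N-methoxy-N-methyloctanamide | CCCCCCCC(=O)N(C)OC
F3 | step 2 | 2,4-dimethoxy-6-methylbenzoic acid | COc1cc(C)c(C(=O)O)c(OC)c1
F4 | step 2 | 2,4-dimethoxy-6-(2-oxononyl)benzoic acid | CCCCCCCC(=O)Cc1cc(OC)cc(OC)c1C(=O)O
F5 | step 2 | 3-heptyl-6,8-dimethoxy-1H-isochromen-1-one | CCCCCCCc1cc2cc(OC)cc(OC)c2c(=O)o1
F6 | step 3 | 8-(benzyloxy)-3-heptyl-6-methoxy-1H-isochromen-1-one | CCCCCCCc1cc2cc(OC)cc(OCc3ccccc3)c2c(=O)o1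
F7 | step 3 | 2-(benzyloxy)-4-methoxy-6-(2-oxononyl)benzoic acid | CCCCCCCC(=O)Cc1cc(OC)cc(OCc2ccccc2)c1C(=O)O
F8 | step 3 | benzyl 4-{[2-(benzyloxy)-4-methoxy-6-(2-oxononyl)benzoyl]oxy}-2-hydroxy-6-methylbenzoate | CCCCCCCC(=O)Cc1cc(OC)cc(OCc2ccccc2)c1C(=O)Oc1cc(C)c(C(=O)OCc2ccccc2)c(O)c1
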